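The route cuts the two exocyclic bonds of the dihydrofuran ring, C7–aryl and C8–C9, back to an intact benzofuran. C7 and C8 are C2 and C3 of that heterocycle, and the trimethoxyphenyl group and C9 lie on opposite faces, the arrangement an electrophile-triggered 1,2-shift from boron delivers. In one operation a benzofuran-2-yl(aryl)boronate is alkylated at C8 by iodomethyl pivalate while the aryl group moves from boron to C7, creating both bonds and both stereocentres; a C2-symmetric diol on boron is relied on for the absolute sense. The precursor is 5-(dimethoxymethyl)-7-methoxybenzofuran, lithiated at C2 and trapped with a chiral 3,4,5-trimethoxyphenylboronic ester.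

Key step: step 5

Assumption: the diol enantiomer is chosen to direct the alkylation to the face of C8 that leads to the (7R,8S) series.

Remark: neolignan numbering (C7, C8, C9) is used for the target; C7 is C2 and C8 is C3 of the benzofuran.

Step 1
Reactants: 1 5-iodovanillin; 2 trimethylsilylacetylene
Product: 4 7-methoxy-2-(trimethylsilyl)-1-benzofuran-5-carbaldehyde, via o-silylethynylphenol 3 (not isolated)
Conditions: PdCl2(PPh3)2 (cat.), CuI (cat.), Et3N, DMF, rt then 70 °C
Reagents that add atoms: none
Why: Sonogashira coupling at the C–I bond is followed in the same pot by Cu/Pd-assisted 5-endo-dig cycloisomerisation of the acidic ortho-phenol onto the silylalkyne (domino Sonogashira–heteroannulation), a standard entry to 2-substituted benzofurans from o-iodophenols that tolerates the free aldehyde.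

Step 2
Reactants: 4 7-methoxy-2-(trimethylsilyl)-1-benzofuran-5-carbaldehyde
Product: 5 7-methoxy-1-benzofuran-5-carbaldehyde
Conditions: TBAF (wet), THF, rt to 50 °C
Reagents that add atoms: none
Why: Fluoride-mediated protodesilylation, in which attack of fluoride on silicon releases the C2 position of the benzofuran for protonation by the water of the reagent, while the aldehyde and the aryl ether are inert.

Step 3
Reactants: 5 7-methoxy-1-benzofuran-5-carbaldehyde
Product: 6 5-(dimethoxymethyl)-7-methoxy-1-benzofuran
Conditions: HC(OMe)3, MeOH, p-TsOH (cat.), rt; Et3N quench; Et3N-deactivated silica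
Reagents that add atoms: trimethyl orthoformate, COC(OC)OC; methanol, CO
Why: Acid-catalysed acetalisation, driven by the orthoester as water scavenger, masks the aldehyde as a base-stable dimethyl acetal so that C2–H can be lithiated in step 5.

Step 4
Reactants: 7 3,4,5-trimethoxyphenylboronic acid; 8 threo-1,2-dicyclohexylethane-1,2-diol (the enantiomer that delivers (2R,3S)-13 in step 5)
Product: 9 trans-4,5-dicyclohexyl-2-(3,4,5-trimethoxyphenyl)-1,3,2-dioxaborolane
Conditions: toluene, reflux, Dean–Stark
Reagents that add atoms: none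
Why: Condensation of a boronic acid with a 1,2-diol (boronic esterification) goes to completion on azeotropic removal of water and gives a robust, hindered dioxaborolane that carries the stereochemical information into step 5.

Step 5
Reactants: 6 5-(dimethoxymethyl)-7-methoxy-1-benzofuran; 9 trans-4,5-dicyclohexyl-2-(3,4,5-trimethoxyphenyl)-1,3,2-dioxaborolane; 10 iodomethyl pivalate
Product: 13 [(2R,3S)-2-(trans-4,5-dicyclohexyl-1,3,2-dioxaborolan-2-yl)-5-(dimethoxymethyl)-7-methoxy-2-(3,4,5-trimethoxyphenyl)-2,3-dihydro-1-benzofuran-3-yl]methyl pivalate, via 2-lithiobenzofuran 11 (not isolated), via lithium boronate 12 (not isolated)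
Conditions: n-BuLi (1.0 equiv), THF, −78 °C; 9, −78 → 0 °C; then 10, THF/MeCN, −40 °C → rt
Reagents that add atoms: none
Why: Proposed new method: C2-lithiation of 6 and addition to boronic ester 9 should give the tetracoordinate boronate 12, whose C3 (C8 of the target) is an electron-rich enol-ether carbon made more nucleophilic by the anionic boron; SN2 attack of this carbon on iodomethyl pivalate forms C8–C9 and builds positive charge at C2 (C7), to which the trimethoxyphenyl group migrates from boron in a concerted 1,2-metallate shift that forms C7–aryl and dearomatises the furan ring. The closest known reaction type is the electrophile-induced dearomative 1,2-migration of indol-2-yl and furan-2-yl boronate complexes in three-component couplings; a benzofuran-2-yl boronate, a one-carbon alkyl halide and auxiliary-based absolute control have not been shown together. No ring is closed. The relative configuration is controlled by the mechanism, because the migrating aryl group must be antiperiplanar to the bond forming at C8, so aryl and CH2OPiv end trans and boron ends cis to C9; the absolute configuration at C8, and with it C7, is to be controlled by the diol on boron, which in the reactive conformer (B–aryl bond perpendicular to the benzofuran plane) holds one cyclohexyl group over one face of C3 and leaves the other open to the electrophile. The step needs lithiation at C2 only, which the far higher acidity of the benzofuran C2–H over the arene and acetal positions secures, and alkylation at C3 and not at oxygen, which the enolate-like polarisation of the boronate and the high SN2 reactivity of the acyloxymethyl iodide secure. Because the auxiliary stays on boron, a minor (7S,8R) adduct would be a diastereomer of 13 and should be removable by chromatography or crystallisation before the auxiliary is lost.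

Step 6
Reactants: 13 [(2R,3S)-2-(trans-4,5-dicyclohexyl-1,3,2-dioxaborolan-2-yl)-5-(dimethoxymethyl)-7-methoxy-2-(3,4,5-trimethoxyphenyl)-2,3-dihydro-1-benzofuran-3-yl]methyl pivalate
Product: 15 [(2R,3S)-5-formyl-7-methoxy-2-(3,4,5-trimethoxyphenyl)-2,3-dihydro-1-benzofuran-3-yl]methyl pivalate, via deborylated acetal 14 (not isolated)
Conditions: TBAF·3H2O, toluene, 45 °C; aqueous wash; then 1 M HCl, THF, rt
Reagents that add atoms: water, O
Why: Stereoretentive protodeboronation of a tertiary benzylic boronic ester, in which fluoride forms the fluoroboronate and water protonates C7 on the side of the departing boron (SE2 with retention), puts H where boron stood, cis to C9, and leaves the aryl group trans; dilute acid then hydrolyses the dimethyl acetal (acetal hydrolysis) without touching the pivalate.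

Step 7
Reactants: 15 [(2R,3S)-5-formyl-7-methoxy-2-(3,4,5-trimethoxyphenyl)-2,3-dihydro-1-benzofuran-3-yl]methyl pivalate
Product: 16 ethyl (E)-3-[(2R,3S)-7-methoxy-3-(pivaloyloxymethyl)-2-(3,4,5-trimethoxyphenyl)-2,3-dihydro-1-benzofuran-5-yl]prop-2-enoate
Conditions: (EtO)2P(O)CH2CO2Et, NaH, THF, 0 °C → rt
Reagents that add atoms: triethyl phosphonoacetate, CCOC(=O)CP(=O)(OCC)OCC
Why: Horner–Wadsworth–Emmons olefination of an aromatic aldehyde with a stabilised phosphonate anion should give the (E)-enoate, and neither the pivalate nor the non-acidic C7 and C8 centres are affected.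

Step 8
Reactants: 16 ethyl (E)-3-[(2R,3S)-7-methoxy-3-(pivaloyloxymethyl)-2-(3,4,5-trimethoxyphenyl)-2,3-dihydro-1-benzofuran-5-yl]prop-2-enoate
Product: 17 (−)-(7R,8S,7'E)-3,4,5,5'-tetramethoxy-4',7-epoxy-8,3'-neolign-7'-ene-9,9'-diol
Conditions: DIBAL-H (excess), CH2Cl2, −78 → 0 °C; Rochelle salt work-up
Reagents that add atoms: none
Why: DIBAL-H reduces the α,β-unsaturated ester by 1,2-addition to the allylic alcohol and reductively cleaves the pivalate to the primary alcohol in the same operation (ester reduction), leaving the E-alkene, the aryl ethers and both stereocentres untouched.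

Compound list

1 | 5-iodovanillin (4-hydroxy-3-iodo-5-methoxybenzaldehyde) | COc1cc(C=O)cc(I)c1O | starting material
2 | trimethylsilylacetylene | C#C[Si](C)(C)C | starting material
3 | 4-hydroxy-3-methoxy-5-[(trimethylsilyl)ethynyl]benzaldehyde | COc1cc(C=O)cc(C#C[Si](C)(C)C)c1O | intermediate (not isolated)
4 | 7-methoxy-2-(trimethylsilyl)-1-benzofuran-5-carbaldehyde | COc1cc(C=O)cc2cc([Si](C)(C)C)oc12 | intermediate
5 | 7-methoxy-1-benzofuran-5-carbaldehyde | COc1cc(C=O)cc2ccoc12 | intermediate
6 | 5-(dimethoxymethyl)-7-methoxy-1-benzofuran | COC(OC)c1cc(OC)c2occc2c1 | intermediate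
7 | 3,4,5-trimethoxyphenylboronic acid | COc1cc(B(O)O)cc(OC)c1OC | starting material
8 | threo-1,2-dicyclohexylethane-1,2-diol (one enantiomer; the structures of 8, 9, 12 and 13 do not show the hand of the diol) | OC(C1CCCCC1)C(O)C1CCCCC1 | starting material
9 | trans-4,5-dicyclohexyl-2-(3,4,5-trimethoxyphenyl)-1,3,2-dioxaborolane | COc1cc(B2OC(C3CCCCC3)C(C3CCCCC3)O2)cc(OC)c1OC | intermediate
10 | iodomethyl pivalate (iodomethyl 2,2-dimethylpropanoate) | CC(C)(C)C(=O)OCI | starting material
11 | 5-(dimethoxymethyl)-7-methoxy-1-benzofuran-2-yllithium | [Li]c1cc2cc(C(OC)OC)cc(OC)c2o1 | intermediate (not isolated)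
12 | lithium trans-4,5-dicyclohexyl-2-[5-(dimethoxymethyl)-7-methoxy-1-benzofuran-2-yl]-2-(3,4,5-trimethoxyphenyl)-1,3,2-dioxaborolan-2-uide | [Li+].COc1cc([B-]2(c3cc4cc(C(OC)OC)cc(OC)c4o3)OC(C3CCCCC3)C(C3CCCCC3)O2)cc(OC)c1OC | intermediate (not isolated)
13 | [(2R,3S)-2-(trans-4,5-dicyclohexyl-1,3,2-dioxaborolan-2-yl)-5-(dimethoxymethyl)-7-methoxy-2-(3,4,5-trimethoxyphenyl)-2,3-dihydro-1-benzofuran-3-yl]methyl pivalate (aryl trans to CH2OPiv, boron cis to it) | COc1cc([C@]2(B3OC(C4CCCCC4)C(C4CCCCC4)O3)Oc3c(OC)cc(C(OC)OC)cc3[C@H]2COC(=O)C(C)(C)C)cc(OC)c1OC | intermediate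
14 | [(2R,3S)-5-(dimethoxymethyl)-7-methoxy-2-(3,4,5-trimethoxyphenyl)-2,3-dihydro-1-benzofuran-3-yl]methyl pivalate (2,3-trans) | COc1cc([C@@H]2Oc3c(OC)cc(C(OC)OC)cc3[C@H]2COC(=O)C(C)(C)C)cc(OC)c1OC | intermediate (not isolated)
15 | [(2R,3S)-5-formyl-7-methoxy-2-(3,4,5-trimethoxyphenyl)-2,3-dihydro-1-benzofuran-3-yl]methyl pivalate (2,3-trans) | COc1cc([C@@H]2Oc3c(OC)cc(C=O)cc3[C@H]2COC(=O)C(C)(C)C)cc(OC)c1OC | intermediate
16 | ethyl (E)-3-[(2R,3S)-7-methoxy-3-(pivaloyloxymethyl)-2-(3,4,5-trimethoxyphenyl)-2,3-dihydro-1-benzofuran-5-yl]prop-2-enoate | COc1cc([C@@H]2Oc3c(OC)cc(/C=C/C(=O)OCC)cc3[C@H]2COC(=O)C(C)(C)C)cc(OC)c1OC | intermediate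
17 | (−)-(7R,8S,7'E)-3,4,5,5'-tetramethoxy-4',7-epoxy-8,3'-neolign-7'-ene-9,9'-diol | COc1cc([C@@H]2Oc3c(OC)cc(/C=C/CO)cc3[C@H]2CO)cc(OC)c1OC | target

Total step count: 8.
Longest linear sequence: 7 steps (steps 1, 2, 3, 5, 6, 7, 8, from 5-iodovanillin); step 4 is a one-step side branch.

Steps most likely to fail

Step 5 (proposed new method). The boronate may fail to alkylate at C8 with aryl migration, for example by reverting to the lithiobenzofuran, which is then alkylated directly. The diol may also discriminate the two faces of C8 only weakly. The fallback uses known chemistry, sets out from 1 and comes back to the route at 14. O-Alkylation of 1 with 3,4,5-trimethoxybenzyl chloride (K2CO3, DMF) would give 3-iodo-5-methoxy-4-[(3,4,5-trimethoxybenzyl)oxy]benzaldehyde F1. Acetalisation as in step 3 would give its dimethyl acetal F2. Pd-catalysed coupling of the aryl iodide with methyl diazoacetate (Pd(PPh3)4, Ag2CO3, Et3N, toluene, rt) would give the aryldiazoacetate F3. Enantioselective intramolecular Rh(II)-carbene insertion into the benzylic C–H bond (Rh2(S-PTTL)4 or its enantiomer, whichever delivers 2R; toluene, −60 °C) should close the ring to the cis ester F4. NaOMe/MeOH would epimerise C3 to the trans ester F5, LiAlH4 would reduce it to the alcohol F6, and PivCl/pyridine would give 14, which enters the acid stage of step 6.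

Step 6. Protonation at C7 may not be cleanly front-side, or the hindered dioxaborolane may bind fluoride slowly, so that forcing conditions erode the configuration at C7. The fallback replaces stereospecific substitution by thermodynamic control, sets out from 13 and comes back at 15. The C–B bond is cleaved without regard to stereochemistry (CsF, wet DMSO, heat) and the acetal is hydrolysed, giving 15 mixed with its C7 epimer, the cis aldehyde F7. Brief treatment with acid (TFA or BF3·OEt2, CH2Cl2, 0 °C) should then equilibrate the mixture through reversible heterolysis of the benzylic C7–O bond. This is the known acid-induced cis-to-trans isomerisation of 2-aryl-3-alkyl-2,3-dihydrobenzofurans with electron-rich aryl groups. C8 is not touched, so the more stable trans isomer 15 should result.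

Step 1. Loss of the silyl group from the alkyne with oxidative alkyne dimerisation, or a stalled cyclisation of the alkynylphenol, may erode the domino process. The fallback avoids the alkyne, sets out from 1 and comes back at 5. Suzuki–Miyaura coupling of 1 with (E)-2-(2-ethoxyvinyl)-4,4,5,5-tetramethyl-1,3,2-dioxaborolane (Pd(dppf)Cl2, K2CO3, dioxane/H2O, 80 °C) would give the enol ether 3-[(E)-2-ethoxyvinyl]-4-hydroxy-5-methoxybenzaldehyde F8. Acid (p-TsOH cat., toluene, 60 °C) should then cyclise it with loss of ethanol to benzofuran 5 directly, which also makes step 2 unnecessary.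

Further compounds

F1 | step 5 | 3-iodo-5-methoxy-4-[(3,4,5-trimethoxybenzyl)oxy]benzaldehyde | COc1cc(C=O)cc(I)c1OCc1cc(OC)c(OC)c(OC)c1
F2 | step 5 | 5-(dimethoxymethyl)-1-iodo-3-methoxy-2-[(3,4,5-trimethoxybenzyl)oxy]benzene | COC(OC)c1cc(OC)c(OCc2cc(OC)c(OC)c(OC)c2)c(I)c1
F3 | step 5 | methyl 2-diazo-2-{5-(dimethoxymethyl)-3-methoxy-2-[(3,4,5-trimethoxybenzyl)oxy]phenyl}acetate | COC(=O)C(=[N+]=[N-])c1cc(C(OC)OC)cc(OC)c1OCc1cc(OC)c(OC)c(OC)c1
F4 | step 5 | methyl (2R,3S)-5-(dimethoxymethyl)-7-methoxy-2-(3,4,5-trimethoxyphenyl)-2,3-dihydro-1-benzofuran-3-carboxylate (2,3-cis) | COc1cc([C@@H]2Oc3c(OC)cc(C(OC)OC)cc3[C@@H]2C(=O)OC)cc(OC)c1OC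
F5 | step 5 | methyl (2R,3R)-5-(dimethoxymethyl)-7-methoxy-2-(3,4,5-trimethoxyphenyl)-2,3-dihydro-1-benzofuran-3-carboxylate (2,3-trans) | COc1cc([C@@H]2Oc3c(OC)cc(C(OC)OC)cc3[C@H]2C(=O)OC)cc(OC)c1OC
F6 | step 5 | [(2R,3S)-5-(dimethoxymethyl)-7-methoxy-2-(3,4,5-trimethoxyphenyl)-2,3-dihydro-1-benzofuran-3-yl]methanol (2,3-trans) | COc1cc([C@@H]2Oc3c(OC)cc(C(OC)OC)cc3[C@H]2CO)cc(OC)c1OC
F7 | step 6 | [(2S,3S)-5-formyl-7-methoxy-2-(3,4,5-trimethoxyphenyl)-2,3-dihydro-1-benzofuran-3-yl]methyl pivalate (2,3-cis) | COc1cc([C@H]2Oc3c(OC)cc(C=O)cc3[C@H]2COC(=O)C(C)(C)C)cc(OC)c1OC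
F8 | step 1 | 3-[(E)-2-ethoxyvinyl]-4-hydroxy-5-methoxybenzaldehyde | CCO/C=C/c1cc(C=O)cc(OC)c1O
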